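**Retrosynthetic overview**

1. The strategy rests on the ring-cis trisubstituted C4=C5 olefin of the ten-membered carbocycle (C1–C10), which lies between the C3 methylene and the lactone carbinol C6. It is traded for a C4–SO2–C5 bridge, so that Ramberg–Bäcklund contraction of the eleven-membered sulfone 27 gives cyclodecadiene 30.
2. Sulfone 27 comes from sulfide 26, closed by S-alkylation (C4 thiolate on the C5 mesylate) of the acyclic C1–C15 chain 21. Chain 21 is joined at C10=C1 by a Wittig reaction of α-silyloxy ketone 13 with ylide 20, which places C14 cis to C2.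
3. C6 and C7 derive from (S)-5-(hydroxymethyl)furan-2(5H)-one by trans conjugate vinylation, and C8 from a reagent-controlled allylboration. The lactone is carried through the sulfur chemistry as its methyl lactol acetal, so that O6 is an ether oxygen and not a free alkoxide next to the sulfone.
4. Ring order: five-membered O6–C12 ring (from the butenolide), eleven-membered thiacycle (step 19), ten-membered carbocycle (step 21), lactone carbonyl restored (step 23), C1–C10 oxirane (step 28).
5. End game: α-methylenation (C13), C8 methacrylate, C14 desilylation, tartrate-controlled epoxidation, C14 acetate.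

Key step: step 21

Remark: germacrane numbering (C1–C15) is used throughout; the acetal carbon C12 (compounds 4–31), the carbinol C10 of 11 and 12 and C11 of 33 and 34 are carried as epimer mixtures and later destroyed, so they are left unassigned in the SMILES; (R)-pent-4-en-2-ol and (+)-Ipc2B(allyl) are taken as commercial.

**Route**

Step 1
Reactants: 1 (S)-5-(hydroxymethyl)furan-2(5H)-one
Product: 2 TBS ether of the butenolide
Conditions: TBSCl, imidazole, CH2Cl2, 0 °C → rt
Reagents that add atoms: tert-butyldimethylsilyl chloride, CC(C)(C)[Si](C)(C)Cl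
Why: O-silylation of the primary alcohol; the bulky silyloxymethyl group at C6 will shield one face of the butenolide in step 2.

Step 2
Reactants: 2 TBS butenolide
Product: 3 trans-vinyl lactone
Conditions: CH2=CHMgBr, CuBr·SMe2 (10 mol %), THF, −78 → −40 °C; aq. NH4Cl
Reagents that add atoms: vinylmagnesium bromide, C=C[Mg]Br
Why: Copper-catalysed conjugate addition; vinyl should add to C7 anti to the C6 silyloxymethyl group, which sets the trans C6/C7 relationship of the future lactone.

Step 3
Reactants: 3 trans-vinyl lactone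
Product: 4 lactol
Conditions: i-Bu2AlH, CH2Cl2, −78 °C; Rochelle salt
Reagents that add atoms: none
Why: Hydride half-reduction of the γ-lactone; the tetrahedral aluminate should survive at −78 °C and give the lactol on work-up.

Step 4
Reactants: 4 lactol
Product: 5 methyl acetal
Conditions: MeI, Ag2O, CH2Cl2, rt, dark
Reagents that add atoms: iodomethane, CI
Why: Purdie-type O-methylation of the hemiacetal hydroxyl under neutral conditions keeps the silyl ether and turns the lactone into a base-stable acetal in which O6 is an ether oxygen.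

Step 5
Reactants: 5 methyl acetal
Product: 7 C8 aldehyde, via secondary ozonide 6 (not isolated)
Conditions: O3, CH2Cl2, −78 °C (Sudan red end point); then PPh3, −78 °C → rt
Reagents that add atoms: ozone, [O-][O+]=O
Why: Ozonolysis with reductive work-up; the terminal vinyl group reacts far faster than the acetal C–H, and the trans-disposed aldehyde is not prone to epimerisation at C7.

Step 6
Reactants: 7 C8 aldehyde
Product: 9 homoallylic alcohol (8R), via borinate 8 (not isolated)
Conditions: (+)-Ipc2B(allyl) (1 M in pentane), Et2O, −78 °C; then NaOH, H2O2, 0 °C → rt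
Reagents that add atoms: (+)-B-allyldiisopinocampheylborane, C=CCB([C@H]1C[C@H]2C[C@@H]([C@@H]1C)C2(C)C)[C@H]1C[C@H]2C[C@@H]([C@@H]1C)C2(C)C
Why: Brown allylboration through a closed chair transition state; the isopinocampheyl ligands should direct allyl to the Re face of the aldehyde and give the 8R carbinol (O8 anti to O6 and to C11) by reagent control.

Step 7
Reactants: 9 homoallylic alcohol
Product: 10 PMB ether
Conditions: NaH, 4-MeOC6H4CH2Cl, n-Bu4NI (cat.), THF/DMF, 0 °C → rt
Reagents that add atoms: 4-methoxybenzyl chloride, COc1ccc(CCl)cc1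
Why: Williamson etherification of the C8 alkoxide; basic conditions leave the acetal and the remote silyl ether untouched.

Step 8
Reactants: 10 PMB ether
Product: 11 10,14-diol
Conditions: K2OsO2(OH)4 (cat.), NMO, acetone/H2O, rt
Reagents that add atoms: N-methylmorpholine N-oxide, C[N+]1([O-])CCOCC1; water, O
Why: OsO4-catalysed dihydroxylation of the terminal alkene; the new C10 carbinol is oxidised in step 10, so its configuration does not matter.

Step 9
Reactants: 11 10,14-diol
Product: 12 C14 TBDPS ether
Conditions: TBDPSCl, imidazole, CH2Cl2, 0 °C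
Reagents that add atoms: tert-butyldiphenylsilyl chloride, CC(C)(C)[Si](Cl)(c1ccccc1)c1ccccc1
Why: Selective silylation of the primary hydroxyl of a 1,2-diol with a bulky chlorosilane.

Step 10
Reactants: 12 C14 TBDPS ether
Product: 13 α-silyloxy ketone
Conditions: Dess–Martin periodinane, NaHCO3, CH2Cl2, rt
Reagents that add atoms: none
Why: Dess–Martin oxidation of the secondary alcohol under buffered, non-basic conditions, which should avoid β-elimination of the C8 ether.

Step 11
Reactants: 14 (R)-pent-4-en-2-ol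
Product: 15 TBS ether of 14
Conditions: TBSCl, imidazole, DMF, rt
Reagents that add atoms: tert-butyldimethylsilyl chloride, CC(C)(C)[Si](C)(C)Cl
Why: O-silylation of the secondary alcohol (C4 oxygen) for the ylide chemistry.

Step 12
Reactants: 15 TBS ether
Product: 17 (R)-4-(TBS-oxy)pentan-1-ol, via B-alkyl-9-BBN 16 (not isolated)
Conditions: 9-BBN, THF, 0 °C → rt; then NaOH, H2O2
Reagents that add atoms: hydrogen peroxide, OO
Why: Anti-Markovnikov hydroboration–oxidation of the terminal alkene gives the C1 primary alcohol.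

Step 13
Reactants: 17 primary alcohol
Product: 18 (R)-iodide
Conditions: I2, PPh3, imidazole, CH2Cl2, 0 °C
Reagents that add atoms: iodine, II
Why: Appel-type iodination of a primary alcohol by SN2 displacement of the oxyphosphonium.

Step 14
Reactants: 18 (R)-iodide
Product: 19 phosphonium iodide
Conditions: PPh3, MeCN, reflux
Reagents that add atoms: triphenylphosphine, c1ccccc1P(c1ccccc1)c1ccccc1
Why: SN2 quaternisation of triphenylphosphine by the primary iodide.

Step 15
Reactants: 19 phosphonium iodide; 13 α-silyloxy ketone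
Product: 21 acyclic (Z)-olefin, via ylide 20 (not isolated)
Conditions: KN(SiMe3)2, THF, −78 °C; then 13, −78 °C → rt
Reagents that add atoms: none
Why: Wittig olefination of an α-alkoxy ketone with a non-stabilised ylide; the α-oxygen substituent is known to steer the ylide-derived chain cis to the CH2OSi group, which should give C14 cis to C2 (C9 trans to C2), and the low temperature limits enolisation toward O8.

Step 16
Reactants: 21 acyclic (Z)-olefin
Product: 22 4,5-diol
Conditions: camphorsulfonic acid (cat.), MeOH/CH2Cl2, 0 °C → rt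
Reagents that add atoms: none
Why: Acid-catalysed methanolysis of the primary and secondary TBS ethers; the primary TBDPS ether and the PMB ether are much slower, and in methanol the acetal stays a methyl acetal.

Step 17
Reactants: 22 4,5-diol
Product: 23 C5 mesylate
Conditions: MsCl (1.05 equiv), 2,4,6-collidine, CH2Cl2, −10 °C
Reagents that add atoms: methanesulfonyl chloride, CS(=O)(=O)Cl
Why: Selective sulfonylation of the primary hydroxyl over the secondary C4 hydroxyl with a hindered base.

Step 18
Reactants: 23 C5 mesylate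
Product: 24 C4 thioacetate (4S)
Conditions: AcSH, PPh3, DIAD, THF, 0 °C
Reagents that add atoms: thioacetic acid, CC(=O)S
Why: Mitsunobu thioesterification of the secondary alcohol with inversion at C4 (R to S); this centre is lost in step 21.

Step 19
Reactants: 24 C4 thioacetate
Product: 26 eleven-membered cyclic sulfide, via potassium thiolate 25 (not isolated)
Conditions: K2CO3, degassed MeOH/THF, 2 mM, slow addition, rt → 40 °C
Reagents that add atoms: none
Why: Methanolysis of the thioacetate releases the C4 thiolate, which should close the thiacycle by intramolecular SN2 displacement of the primary mesylate (11-exo-tet) under high dilution.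

Step 20
Reactants: 26 cyclic sulfide
Product: 27 eleven-membered cyclic sulfone
Conditions: (NH4)6Mo7O24·4H2O (cat.), 30 % H2O2, EtOH, 0 °C → rt
Reagents that add atoms: hydrogen peroxide, OO
Why: Molybdate-catalysed peroxide oxidation of sulfide to sulfone, which is chemoselective over the trisubstituted olefin when no free allylic alcohol is present.

Step 21
Reactants: 27 eleven-membered cyclic sulfone
Product: 30 cyclodecadiene, via α-bromo sulfone 28 (not isolated), via episulfone 29 (not isolated)
Conditions: CBr2F2, KOH/Al2O3, t-BuOH/CH2Cl2, 5 °C → rt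
Reagents that add atoms: none
Why: Hydroxide on alumina removes the more acidic C5–H (between the sulfone and the ether carbon C6), the carbanion takes bromine from CBr2F2 to give 28, the tertiary C4–H is then removed and the C4 carbanion displaces bromide in a 3-exo-tet closure to episulfone 29, which loses SO2 cheletropically to leave C4=C5. This is a Ramberg–Bäcklund rearrangement with in situ halogenation, and the closest known type is the ring contraction of macrocyclic sulfones to medium-ring cycloalkenes. The ten-membered carbocycle is closed by that 3-exo-tet C4–C5 bond formation inside the eleven-membered thiacycle, and extrusion turns the bicyclic episulfone into the monocyclic diene. No stereocentre is created and the C4 centre of 27 is destroyed, so its configuration is immaterial. The step needs the ring-cis (4Z) olefin, which should follow from the kinetically preferred cis-fused episulfone of the medium ring and its stereospecific extrusion, faster than epimerisation at C5 under hydroxide. Chemoselectivity rests on the substrate: O6 is an acetal ether oxygen, so there is no alkoxide to close an epoxy sulfone on brominated C5 or to start retro-aldol cleavage, it is a poor leaving group for β-elimination from the C5 carbanion, and no other C–H is comparably acidic.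

Step 22
Reactants: 30 cyclodecadiene
Product: 31 lactol
Conditions: AcOH/THF/H2O (3:1:1), 40 °C
Reagents that add atoms: water, O
Why: Mild acid hydrolysis of the 2-methoxytetrahydrofuran acetal; the silyl ether, the PMB ether and the diene should tolerate aqueous acetic acid.

Step 23
Reactants: 31 lactol
Product: 32 γ-lactone
Conditions: PhI(OAc)2, TEMPO (cat.), CH2Cl2, rt
Reagents that add atoms: none
Why: Oxoammonium (TEMPO) oxidation of the lactol to the trans-fused 12,6-lactone; no other free hydroxyl is present.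

Step 24
Reactants: 32 γ-lactone
Product: 35 α-methylene lactone, via Mannich base 33 (not isolated), via ammonium iodide 34 (not isolated)
Conditions: LiN(iPr)2, THF, −78 °C; CH2=NMe2+ I−, −78 °C → rt; then MeI, MeOH/CH2Cl2; then aq. NaHCO3
Reagents that add atoms: N,N-dimethylmethyleneiminium iodide (Eschenmoser's salt), C=[N+](C)C.[I-]
Why: Mannich reaction of the lactone enolate at C11, N-quaternisation and base-induced β-elimination install the exocyclic C11=C13 methylene.

Step 25
Reactants: 35 α-methylene lactone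
Product: 36 C8 alcohol
Conditions: DDQ, CH2Cl2/pH 7 buffer, 0 °C
Reagents that add atoms: none
Why: Oxidative cleavage of the PMB ether by hydride abstraction; it is done before the acid-sensitive epoxide exists.

Step 26
Reactants: 36 C8 alcohol
Product: 37 C8 methacrylate
Conditions: methacrylic anhydride, Et3N, DMAP, CH2Cl2, rt
Reagents that add atoms: methacrylic anhydride, C=C(C)C(=O)OC(=O)C(C)=C
Why: DMAP-catalysed acylation of the secondary C8 hydroxyl while C14 is still silylated.

Step 27
Reactants: 37 C8 methacrylate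
Product: 38 C14 allylic alcohol
Conditions: HF·pyridine, pyridine, THF, 0 °C → rt
Reagents that add atoms: none
Why: Fluoride desilylation under weakly acidic, non-nucleophilic conditions that spare the two acrylate-type esters.

Step 28
Reactants: 38 C14 allylic alcohol
Product: 39 epoxy alcohol (1R,10S)
Conditions: Ti(OiPr)4 (20 mol %), L-(+)-diethyl tartrate (24 mol %), t-BuOOH, 4 Å MS, CH2Cl2, −20 °C
Reagents that add atoms: tert-butyl hydroperoxide, CC(C)(C)OO
Why: Sharpless asymmetric epoxidation; only the olefin bearing the free allylic hydroxyl (C10=C1) reacts, and the L-(+)-tartrate complex should deliver oxygen to the face that gives the 10S,1R oxirane (the 2S sense at the carbinol-bearing carbon), on what should be the exposed outer face of the ring-trans olefin.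

Step 29
Reactants: 39 epoxy alcohol
Product: 40 target
Conditions: Ac2O, pyridine, DMAP (cat.), CH2Cl2, 0 °C
Reagents that add atoms: acetic anhydride, CC(=O)OC(C)=O
Why: Acetylation of the primary C14 hydroxyl under basic conditions that leave the oxirane intact.

**Compound list**

1 | (S)-5-(hydroxymethyl)furan-2(5H)-one | OC[C@H]1OC(=O)C=C1 | starting material
2 | (S)-5-[(tert-butyldimethylsilyloxy)methyl]furan-2(5H)-one | CC(C)(C)[Si](C)(C)OC[C@H]1OC(=O)C=C1 | intermediate
3 | (4R,5S)-5-[(tert-butyldimethylsilyloxy)methyl]-4-vinyldihydrofuran-2(3H)-one (C6/C7 trans) | CC(C)(C)[Si](C)(C)OC[C@H]1OC(=O)C[C@@H]1C=C | intermediate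
4 | lactol of 3, (4R,5S)-5-[(TBS-oxy)methyl]-4-vinyltetrahydrofuran-2-ol, C12 anomers | CC(C)(C)[Si](C)(C)OC[C@H]1OC(O)C[C@@H]1C=C | intermediate
5 | methyl acetal, tert-butyl{[(2S,3R)-5-methoxy-3-vinyltetrahydrofuran-2-yl]methoxy}dimethylsilane, C12 anomers | CC(C)(C)[Si](C)(C)OC[C@H]1OC(OC)C[C@@H]1C=C | intermediate
6 | secondary ozonide (1,2,4-trioxolane) on the former vinyl group of 5 | CC(C)(C)[Si](C)(C)OC[C@H]1OC(OC)C[C@@H]1C2OCOO2 | intermediate (not isolated)
7 | (2S,3S)-2-[(TBS-oxy)methyl]-5-methoxytetrahydrofuran-3-carbaldehyde (C8 aldehyde, C6/C7 trans) | CC(C)(C)[Si](C)(C)OC[C@H]1OC(OC)C[C@@H]1C=O | intermediate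
8 | O-diisopinocampheylboryl (borinate) derivative of alcohol 9 | CC(C)(C)[Si](C)(C)OC[C@H]1OC(OC)C[C@@H]1[C@H](OB([C@H]2C[C@H]3C[C@@H]([C@@H]2C)C3(C)C)[C@H]2C[C@H]3C[C@@H]([C@@H]2C)C3(C)C)CC=C | intermediate (not isolated)
9 | 8R homoallylic alcohol: acetal 5 with CH(OH)CH2CH=CH2 (C8 R) in place of vinyl | CC(C)(C)[Si](C)(C)OC[C@H]1OC(OC)C[C@@H]1[C@H](O)CC=C | intermediate
10 | C8 4-methoxybenzyl ether of 9 | CC(C)(C)[Si](C)(C)OC[C@H]1OC(OC)C[C@@H]1[C@H](OCc2ccc(OC)cc2)CC=C | intermediate
11 | 10,14-diol from 10 (C10 epimers) | CC(C)(C)[Si](C)(C)OC[C@H]1OC(OC)C[C@@H]1[C@H](OCc2ccc(OC)cc2)CC(O)CO | intermediate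
12 | C14 tert-butyldiphenylsilyl ether of 11 with free C10 carbinol (C10 epimers) | CC(C)(C)[Si](C)(C)OC[C@H]1OC(OC)C[C@@H]1[C@H](OCc2ccc(OC)cc2)CC(O)CO[Si](c3ccccc3)(c4ccccc4)C(C)(C)C | intermediate
13 | C10 ketone: C5 TBS ether, O6–C12 methyl acetal, C8 PMB ether (8R), C14 TBDPS ether | CC(C)(C)[Si](C)(C)OC[C@H]1OC(OC)C[C@@H]1[C@H](OCc2ccc(OC)cc2)CC(=O)CO[Si](c3ccccc3)(c4ccccc4)C(C)(C)C | intermediate
14 | (R)-pent-4-en-2-ol | C=CC[C@@H](C)O | starting material
15 | (R)-tert-butyldimethyl(pent-4-en-2-yloxy)silane | C=CC[C@@H](C)O[Si](C)(C)C(C)(C)C | intermediate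
16 | B-[(R)-4-(TBS-oxy)pentyl]-9-borabicyclo[3.3.1]nonane | B1(CCC[C@@H](C)O[Si](C)(C)C(C)(C)C)C2CCCC1CCC2 | intermediate (not isolated)
17 | (R)-4-(tert-butyldimethylsilyloxy)pentan-1-ol | OCCC[C@@H](C)O[Si](C)(C)C(C)(C)C | intermediate
18 | (R)-tert-butyl[(5-iodopentan-2-yl)oxy]dimethylsilane | ICCC[C@@H](C)O[Si](C)(C)C(C)(C)C | intermediate
19 | [(R)-4-(tert-butyldimethylsilyloxy)pentyl]triphenylphosphonium iodide | [I-].c1ccccc1[P+](c1ccccc1)(c1ccccc1)CCC[C@@H](C)O[Si](C)(C)C(C)(C)C | intermediate
20 | ylide of 19, [(R)-4-(TBS-oxy)pentylidene]triphenylphosphorane | c1ccccc1P(c1ccccc1)(c1ccccc1)=CCC[C@@H](C)O[Si](C)(C)C(C)(C)C | intermediate (not isolated)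
21 | acyclic C1–C15 chain: C10=C1 with C14 cis to C2 (CIP Z), C4 (R) TBS ether, C5 TBS ether, O6–C12 methyl acetal, C8 PMB ether, C14 TBDPS ether | CC(C)(C)[Si](C)(C)OC[C@H]1OC(OC)C[C@@H]1[C@H](OCc2ccc(OC)cc2)C/C(CO[Si](c3ccccc3)(c4ccccc4)C(C)(C)C)=C/CC[C@@H](C)O[Si](C)(C)C(C)(C)C | intermediate
22 | 4,5-diol of 21 (C4 R secondary alcohol, C5 primary alcohol) | OC[C@H]1OC(OC)C[C@@H]1[C@H](OCc2ccc(OC)cc2)C/C(CO[Si](c3ccccc3)(c4ccccc4)C(C)(C)C)=C/CC[C@@H](C)O | intermediate
23 | C5 methanesulfonate of 22 with free C4 hydroxyl | CS(=O)(=O)OC[C@H]1OC(OC)C[C@@H]1[C@H](OCc2ccc(OC)cc2)C/C(CO[Si](c3ccccc3)(c4ccccc4)C(C)(C)C)=C/CC[C@@H](C)O | intermediate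
24 | C5 mesylate with C4 (S) S-acetyl thioester | CS(=O)(=O)OC[C@H]1OC(OC)C[C@@H]1[C@H](OCc2ccc(OC)cc2)C/C(CO[Si](c3ccccc3)(c4ccccc4)C(C)(C)C)=C/CC[C@H](C)SC(C)=O | intermediate
25 | potassium C4 thiolate of 24 | [K+].CS(=O)(=O)OC[C@H]1OC(OC)C[C@@H]1[C@H](OCc2ccc(OC)cc2)C/C(CO[Si](c3ccccc3)(c4ccccc4)C(C)(C)C)=C/CC[C@H](C)[S-] | intermediate (not isolated)
26 | eleven-membered cyclic sulfide (S between C4 and C5; 4S), trans-fused O6–C12 methyl acetal ring, C8 PMB ether, C14 TBDPS ether, ring-trans C10=C1 | COc1ccc(CO[C@@H]2C/C(CO[Si](c4ccccc4)(c5ccccc5)C(C)(C)C)=C/CC[C@H](C)SC[C@H]3OC(OC)C[C@H]23)cc1 | intermediate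
27 | eleven-membered cyclic sulfone (S,S-dioxide of 26) | COc1ccc(CO[C@@H]2C/C(CO[Si](c4ccccc4)(c5ccccc5)C(C)(C)C)=C/CC[C@H](C)S(=O)(=O)C[C@H]3OC(OC)C[C@H]23)cc1 | intermediate
28 | C5-bromo derivative of sulfone 27 (C5 epimers) | COc1ccc(CO[C@@H]2C/C(CO[Si](c4ccccc4)(c5ccccc5)C(C)(C)C)=C/CC[C@H](C)S(=O)(=O)C(Br)[C@H]3OC(OC)C[C@H]23)cc1 | intermediate (not isolated)
29 | cis-fused episulfone: thiirane 1,1-dioxide across C4 and C5 of the ten-membered ring (C3 and C6 cis) | COc1ccc(CO[C@@H]2C/C(CO[Si](c4ccccc4)(c5ccccc5)C(C)(C)C)=C/CCC6(C)C([C@H]3OC(OC)C[C@H]23)S6(=O)=O)cc1 | intermediate (not isolated)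
30 | cyclodeca-1(10),4-diene: C4=C5 ring-cis (4Z), C10=C1 ring-trans, O6–C12 methyl acetal, C8 PMB ether, C14 TBDPS ether | COc1ccc(CO[C@@H]2C/C(CO[Si](c4ccccc4)(c5ccccc5)C(C)(C)C)=C/CC/C(C)=C\[C@H]3OC(OC)C[C@H]23)cc1 | intermediate
31 | lactol of 30 (C12 hemiacetal, anomers) | COc1ccc(CO[C@@H]2C/C(CO[Si](c4ccccc4)(c5ccccc5)C(C)(C)C)=C/CC/C(C)=C\[C@H]3OC(O)C[C@H]23)cc1 | intermediate
32 | trans-fused 12,6-lactone with C8 PMB ether and C14 TBDPS ether | COc1ccc(CO[C@@H]2C/C(CO[Si](c4ccccc4)(c5ccccc5)C(C)(C)C)=C/CC/C(C)=C\[C@H]3OC(=O)C[C@H]23)cc1 | intermediate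
33 | C11 (dimethylamino)methyl lactone (Mannich base) | COc1ccc(CO[C@@H]2C/C(CO[Si](c4ccccc4)(c5ccccc5)C(C)(C)C)=C/CC/C(C)=C\[C@H]3OC(=O)C(CN(C)C)[C@H]23)cc1 | intermediate (not isolated)
34 | C11 (trimethylammonio)methyl lactone iodide | [I-].COc1ccc(CO[C@@H]2C/C(CO[Si](c4ccccc4)(c5ccccc5)C(C)(C)C)=C/CC/C(C)=C\[C@H]3OC(=O)C(C[N+](C)(C)C)[C@H]23)cc1 | intermediate (not isolated)
35 | α-methylene lactone (C11=C13) with C8 PMB ether and C14 TBDPS ether | COc1ccc(CO[C@@H]2C/C(CO[Si](c4ccccc4)(c5ccccc5)C(C)(C)C)=C/CC/C(C)=C\[C@H]3OC(=O)C(=C)[C@H]23)cc1 | intermediate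
36 | 8R alcohol of the α-methylene lactone, C14 TBDPS ether | O[C@@H]1C/C(CO[Si](c3ccccc3)(c4ccccc4)C(C)(C)C)=C/CC/C(C)=C\[C@H]2OC(=O)C(=C)[C@@H]21 | intermediate
37 | C8 methacrylate, C14 TBDPS ether | C=C(C)C(=O)O[C@@H]1C/C(CO[Si](c3ccccc3)(c4ccccc4)C(C)(C)C)=C/CC/C(C)=C\[C@H]2OC(=O)C(=C)[C@@H]21 | intermediate
38 | C8 methacrylate with free C14 allylic alcohol | C=C(C)C(=O)O[C@@H]1C/C(CO)=C/CC/C(C)=C\[C@H]2OC(=O)C(=C)[C@@H]21 | intermediate
39 | (1R,10S)-1,10-epoxide with free C14 hydroxyl | C=C(C)C(=O)O[C@@H]1C[C@@]2(CO)O[C@@H]2CC/C(C)=C\[C@H]2OC(=O)C(=C)[C@@H]21 | intermediate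
40 | CNP0150481.2: (1R,6R,7R,8R,10S,4Z)-14-acetoxy-1,10-epoxy-8-methacryloyloxygermacra-4,11(13)-dien-12,6-olide | C=C(C)C(=O)O[C@@H]1C[C@@]2(COC(C)=O)O[C@@H]2CC/C(C)=C\[C@H]2OC(=O)C(=C)[C@@H]21 | target

**Step count and risks**

Total step count: 29. Longest linear sequence: 25 steps (steps 1–10 and 15–29); steps 11–14 make the ylide precursor.

Steps most likely to fail:

1. Step 21 (ring contraction). The C5 carbanion may expel O6 (β-elimination opening the five-membered ring) or be brominated twice before the slower removal of the tertiary C4–H, and closure through a trans-fused episulfone would give the ring-trans olefin. Fallback, setting out from diol 22 and coming back at 30: Dess–Martin oxidation of both hydroxyls gives keto aldehyde F1. Reductive coupling with low-valent titanium (TiCl3(DME)1.5, Zn–Cu, DME, 25 °C, slow addition) closes the ten-membered ring at C4–C5 as the pinacol, from which the cis-4,5-diol F2 is separated. Thiocarbonyldiimidazole converts it into the cyclic thionocarbonate F3. Corey–Winter fragmentation with 1,3-dimethyl-2-phenyl-1,3,2-diazaphospholidine at 40 °C is a stereospecific syn elimination and should give the ring-cis olefin 30.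

2. Step 19 (thiacycle closure). Intermolecular S-alkylation and disulfide formation may outrun the slow displacement at the β-branched, β-oxygenated C5 in a strained eleven-membered transition state. Fallback, setting out from diol 22 and coming back at 26: the roles of the two carbons are reversed. Primary-selective Mitsunobu reaction with thioacetic acid gives the C5 thioacetate F4 with free C4 hydroxyl, and mesylation (MsCl, Et3N) gives the C4 mesylate F5. With K2CO3 in methanol at high dilution the unhindered primary C5 thiolate closes the ring by SN2 at C4 with inversion, which gives the same 4S sulfide 26.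

3. Step 15 (trisubstituted olefin). The olefin geometry may erode (chain trans to C14), or the basic ylide may enolise the ketone toward β-elimination of the C8 ether. Fallback, setting out from iodide 18 and ketone 13 and coming back at 21: Arbuzov reaction of 18 with ethyl diphenylphosphinite gives the alkyldiphenylphosphine oxide F6. Lithiation (n-BuLi, THF, −78 °C) and addition to 13 give β-hydroxy phosphine oxides, from which the diastereomer F7 that leads to the required olefin is separated by chromatography. Its stereospecific syn elimination (NaH, DMF, 50 °C; Horner–Wittig) should give 21 as a single geometric isomer.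

**Further compounds**

F1 | step 21 | keto aldehyde: C5 aldehyde and C4 methyl ketone of chain 22 | O=C[C@H]1OC(OC)C[C@@H]1[C@H](OCc2ccc(OC)cc2)C/C(CO[Si](c3ccccc3)(c4ccccc4)C(C)(C)C)=C/CCC(C)=O
F2 | step 21 | ten-membered cis-4,5-diol (C4 tertiary, C5 secondary carbinol) | COc1ccc(CO[C@@H]2C/C(CO[Si](c4ccccc4)(c5ccccc5)C(C)(C)C)=C/CCC(C)(O)C(O)[C@H]3OC(OC)C[C@H]23)cc1
F3 | step 21 | cyclic 4,5-thionocarbonate of F2 | COc1ccc(CO[C@@H]2C/C(CO[Si](c4ccccc4)(c5ccccc5)C(C)(C)C)=C/CCC6(C)OC(=S)OC6[C@H]3OC(OC)C[C@H]23)cc1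
F4 | step 19 | C5 S-acetyl thioester with free C4 (R) hydroxyl | CC(=O)SC[C@H]1OC(OC)C[C@@H]1[C@H](OCc2ccc(OC)cc2)C/C(CO[Si](c3ccccc3)(c4ccccc4)C(C)(C)C)=C/CC[C@@H](C)O
F5 | step 19 | C5 S-acetyl thioester with C4 (R) methanesulfonate | CC(=O)SC[C@H]1OC(OC)C[C@@H]1[C@H](OCc2ccc(OC)cc2)C/C(CO[Si](c3ccccc3)(c4ccccc4)C(C)(C)C)=C/CC[C@@H](C)OS(C)(=O)=O
F6 | step 15 | [(R)-4-(tert-butyldimethylsilyloxy)pentyl]diphenylphosphine oxide | O=P(c1ccccc1)(c1ccccc1)CCC[C@@H](C)O[Si](C)(C)C(C)(C)C
F7 | step 15 | β-hydroxy phosphine oxide: C10 tertiary alcohol, C1 diphenylphosphinoyl adduct of 13 and F6 | CC(C)(C)[Si](C)(C)OC[C@H]1OC(OC)C[C@@H]1[C@H](OCc2ccc(OC)cc2)CC(O)(CO[Si](c3ccccc3)(c4ccccc4)C(C)(C)C)C(CC[C@@H](C)O[Si](C)(C)C(C)(C)C)P(=O)(c5ccccc5)c6ccccc6
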